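**Plan**

1. Labels: ring C1 (quaternary; CH2OH and homofarnesyl), C2 (hydroxypropyl), C3 (alkylidene), C4, C5, C6 (C(OH)CH3); Cα is the exocyclic enal carbon.
2. C6(OH)(CH3)–C1–CH2OH is a reduced acetoacetate, so with a helper ketone at C4 the ring bond C5–C6 is an aldol bond and C1–C2 a Michael bond. The ring is cut to tert-butyl 2-homofarnesylacetoacetate and a seven-carbon enone; Cα and the formyl carbon are cut off as a dimethoxyacetyl unit.
3. Forward: acetoacetate alkylation, Pd–BINAP Michael addition (sets C1 and C2), then enamine aldol closure of ring C1–C6 through C5–C6 (sets C6 from C1 and C2).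
4. The C4 ketone is used twice more: it directs a Claisen acylation to C3, then leaves as its enol triflate (formate reduction) to give the C3=C4 enone.
5. Methylenation gives the diene C4=C3–Cα=CH2; chromium-catalysed 1,4-hydrogenation moves the double bond to C3=Cα and fixes its geometry (new methyl cis to C4, formyl carbon cis to C2).
6. Ester reduction and mild acid (acetal, silyl ether) release the target.

Key step: step 5

Assumption: (3E,7E)-homofarnesol (1) is a catalogue compound; the (R)-BINAP complex in step 4 is taken to give the (2R,3R) adduct, and the (S)-BINAP complex is used if the sense at the quaternary carbon proves opposite.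
Notation: TBS = tert-butyldimethylsilyl; homofarnesyl = (3E,7E)-4,8,12-trimethyltrideca-3,7,11-trien-1-yl.

**Step 1**
Reactants: 1 (3E,7E)-4,8,12-trimethyltrideca-3,7,11-trien-1-ol (homofarnesol)
Product: 2 (3E,7E)-1-iodo-4,8,12-trimethyltrideca-3,7,11-triene (homofarnesyl iodide)
Conditions: I2, PPh3, imidazole, CH2Cl2, 0 → 23 °C
Reagents that add atoms: iodine, II
Why: Appel-type iodination displaces the oxyphosphonium of the primary alcohol by iodide (SN2) and should leave the trisubstituted alkenes untouched.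

**Step 2**
Reactants: 3 tert-butyl 3-oxobutanoate; 2 homofarnesyl iodide
Product: 4 tert-butyl (5E,9E)-2-acetyl-6,10,14-trimethylpentadeca-5,9,13-trienoate (racemic)
Conditions: NaH, THF/DMF, 0 °C; then 2, 60 °C
Reagents that add atoms: none
Why: Acetoacetic ester alkylation of the sodium enolate with a primary iodide should give the mono-C-alkylated keto ester, used as the racemate because its stereocentre is enolisable.

**Step 3**
Reactants: 5 4-[(tert-butyldimethylsilyl)oxy]butanal; 6 1-(triphenyl-λ5-phosphanylidene)propan-2-one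
Product: 7 (3E)-7-[(tert-butyldimethylsilyl)oxy]hept-3-en-2-one
Conditions: CH2Cl2, 40 °C
Reagents that add atoms: none
Why: Wittig olefination with the stabilised acetonyl ylide should give the (E)-enone.

**Step 4**
Reactants: 4 keto ester; 7 enone
Product: 8 tert-butyl (2R,3R)-2-acetyl-3-{3-[(TBS)oxy]propyl}-5-oxo-2-homofarnesylhexanoate
Conditions: [Pd((R)-BINAP)(H2O)2](OTf)2 (10 mol%), THF, 0 °C
Reagents that add atoms: none
Why: Catalytic asymmetric Michael addition through a chiral divalent palladium enolate: the BINAP-bound O,O-chelated enolate of 4 exposes one face of C1, and the enone (activated by the acid released on enolate formation) is expected to add in an open transition state with its β-hydrogen over the chelate and its β-chain anti to the tert-butyl ester, which sets quaternary C1 and C2 together.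

**Step 5**
Reactants: 8 Michael adduct
Product: 9 tert-butyl (1R,2S,6R)-6-{3-[(TBS)oxy]propyl}-2-hydroxy-2-methyl-4-oxo-1-homofarnesylcyclohexane-1-carboxylate (hydroxyl cis to the ester and to the silyloxypropyl chain)
Conditions: (S)-proline (30 mol%), DMSO, 23 °C
Reagents that add atoms: none
Why: Proline condenses only with the unhindered C4 methyl ketone, the terminal enamine carbon C5 adds to the C6 carbonyl (activated by the geminal ester), and hydrolysis gives the β-hydroxy ketone; this is an intramolecular enamine aldol, the ketol stage of a Robinson annulation, with the Hajos–Parrish reaction as closest precedent. Ring C1–C6 closes in the 6-(enolendo)-exo-trig mode. C6 is set by the chair transition state fixed by C1 and C2: with the C2 chain equatorial the ester on C1 is axial, the methyl of the acceptor carbonyl takes the axial site anti to that ester (gauche to only one C1 substituent), and the oxygen takes the equatorial site gauche to the ester, where the forming hydroxyl can hydrogen-bond; since the aldol is reversible here, the same isomer is also the expected thermodynamic one. The step needs regioselectivity between the two methyl ketones and between C5 and C3 of the donor, secured by the congestion at C6 next to quaternary C1 and by the four-membered ring that C3 attack would require; it must also stop before dehydration, which room temperature and the amino acid catalyst favour.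

**Step 6**
Reactants: 9 ketol; 10 methyl 2,2-dimethoxyacetate
Product: 11 tert-butyl (1R,2S,6R)-6-{3-[(TBS)oxy]propyl}-5-(2,2-dimethoxyacetyl)-2,4-dihydroxy-2-methyl-1-homofarnesylcyclohex-4-ene-1-carboxylate (enol form of the β-diketone)
Conditions: LiN(SiMe3)2 (3.2 equiv), THF, −78 °C; then 10, −78 → 0 °C; aq. NH4Cl
Reagents that add atoms: none
Why: Crossed Claisen condensation: the lithium alkoxide at C6 and the fully substituted C6 should steer kinetic deprotonation of the C4 ketone to C3, the activated non-enolisable ester acylates that enolate at carbon, and the excess base holds the product as its β-diketonate, which blocks retro-aldol cleavage.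

**Step 7**
Reactants: 11 β-diketone
Product: 12 tert-butyl (1R,2S,6R)-6-{3-[(TBS)oxy]propyl}-5-(2,2-dimethoxyacetyl)-2-hydroxy-2-methyl-4-{[(trifluoromethyl)sulfonyl]oxy}-1-homofarnesylcyclohex-4-ene-1-carboxylate
Conditions: NaH (1.05 equiv), THF, 0 °C; then PhNTf2, 0 → 23 °C
Reagents that add atoms: N-phenylbis(trifluoromethanesulfonimide), O=S(=O)(N(c1ccccc1)S(=O)(=O)C(F)(F)F)C(F)(F)F
Why: Enol triflate formation from the β-diketonate is expected at the ring oxygen, as for 2-acylcyclohexanones whose enol double bond is endocyclic, the exocyclic oxygen being less basic next to the acetal; one equivalent of base leaves the tertiary hydroxyl alone.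

**Step 8**
Reactants: 12 enol triflate
Product: 13 tert-butyl (1R,2S,6R)-6-{3-[(TBS)oxy]propyl}-5-(2,2-dimethoxyacetyl)-2-hydroxy-2-methyl-1-homofarnesylcyclohex-4-ene-1-carboxylate
Conditions: Pd(OAc)2 (5 mol%), PPh3 (10 mol%), HCO2H, nBu3N, DMF, 60 °C
Reagents that add atoms: none
Why: Palladium-catalysed formate reduction of the enol triflate (oxidative addition to zerovalent palladium, formate exchange, decarboxylation, C–H reductive elimination) replaces the helper oxygen at C4 by hydrogen and leaves the C3=C4 enone.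

**Step 9**
Reactants: 13 enone
Product: 14 tert-butyl (1R,2S,6R)-6-{3-[(TBS)oxy]propyl}-5-(3,3-dimethoxyprop-1-en-2-yl)-2-hydroxy-2-methyl-1-homofarnesylcyclohex-4-ene-1-carboxylate
Conditions: Ph3PCH3Br, KOtBu, THF, 0 → 23 °C
Reagents that add atoms: methyltriphenylphosphonium bromide, C[P+](c1ccccc1)(c1ccccc1)c1ccccc1.[Br-]
Why: Wittig methylenation of the electrophilic α-keto acetal carbonyl brings in the carbon that becomes the enal methyl and creates the diene C4=C3–Cα=CH2.

**Step 10**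
Reactants: 14 diene
Product: 15 tert-butyl (1R,2S,5Z,6R)-6-{3-[(TBS)oxy]propyl}-5-(1,1-dimethoxypropan-2-ylidene)-2-hydroxy-2-methyl-1-homofarnesylcyclohexane-1-carboxylate
Conditions: (η6-naphthalene)Cr(CO)3 (20 mol%), H2 (50 bar), THF, 45 °C
Reagents that add atoms: none
Why: Chromium tricarbonyl-catalysed 1,4-hydrogenation: the Cr(CO)3 fragment binds only the conjugated diene in its s-cis form and delivers both hydrogens to its termini (C4 and the methylene), so the new C3=Cα bond should carry the new methyl cis to C4 and the acetal cis to C2, while the isolated trisubstituted alkenes are not bound.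

**Step 11**
Reactants: 15 ester
Product: 16 (1S,2S,3R,4Z)-3-{3-[(TBS)oxy]propyl}-4-(1,1-dimethoxypropan-2-ylidene)-2-(hydroxymethyl)-1-methyl-2-homofarnesylcyclohexan-1-ol
Conditions: LiAlH4, THF, 0 → 65 °C; aq. Rochelle salt
Reagents that add atoms: none
Why: Hydride reduction of the hindered tert-butyl ester to the primary alcohol, helped by the neighbouring aluminium alkoxide at C6; acetal, silyl ether and alkenes are inert to LiAlH4.

**Step 12**
Reactants: 16 diol acetal
Product: 18 (2Z)-2-[(2R,3S,4S)-4-hydroxy-3-(hydroxymethyl)-2-(3-hydroxypropyl)-4-methyl-3-homofarnesylcyclohexylidene]propanal (target), via enal silyl ether 17 (not isolated)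
Conditions: AcOH/THF/H2O (3:1:1), 23 → 40 °C
Reagents that add atoms: water, O
Why: Mild aqueous acid should hydrolyse the allylic dimethyl acetal first and then cleave the primary silyl ether, acetic acid being too weak to isomerise the tetrasubstituted enal or ionise the tertiary alcohol.

**Compound list**

1 | (3E,7E)-4,8,12-trimethyltrideca-3,7,11-trien-1-ol (homofarnesol) | CC(C)=CCC/C(C)=C/CC/C(C)=C/CCO | starting material
2 | (3E,7E)-1-iodo-4,8,12-trimethyltrideca-3,7,11-triene | CC(C)=CCC/C(C)=C/CC/C(C)=C/CCI | intermediate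
3 | tert-butyl 3-oxobutanoate | CC(=O)CC(=O)OC(C)(C)C | starting material
4 | tert-butyl (5E,9E)-2-acetyl-6,10,14-trimethylpentadeca-5,9,13-trienoate (racemic) | CC(C)=CCC/C(C)=C/CC/C(C)=C/CCC(C(C)=O)C(=O)OC(C)(C)C | intermediate
5 | 4-[(tert-butyldimethylsilyl)oxy]butanal | O=CCCCO[Si](C)(C)C(C)(C)C | starting material
6 | 1-(triphenyl-λ5-phosphanylidene)propan-2-one | CC(=O)C=P(c1ccccc1)(c1ccccc1)c1ccccc1 | starting material
7 | (3E)-7-[(tert-butyldimethylsilyl)oxy]hept-3-en-2-one | CC(=O)/C=C/CCCO[Si](C)(C)C(C)(C)C | intermediate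
8 | tert-butyl (2R,3R)-2-acetyl-3-{3-[(TBS)oxy]propyl}-5-oxo-2-homofarnesylhexanoate | CC(C)=CCC/C(C)=C/CC/C(C)=C/CC[C@@](C(C)=O)(C(=O)OC(C)(C)C)[C@H](CCCO[Si](C)(C)C(C)(C)C)CC(C)=O | intermediate
9 | tert-butyl (1R,2S,6R)-6-{3-[(TBS)oxy]propyl}-2-hydroxy-2-methyl-4-oxo-1-homofarnesylcyclohexane-1-carboxylate | CC(C)=CCC/C(C)=C/CC/C(C)=C/CC[C@@]1(C(=O)OC(C)(C)C)[C@H](CCCO[Si](C)(C)C(C)(C)C)CC(=O)C[C@]1(C)O | intermediate
10 | methyl 2,2-dimethoxyacetate | COC(OC)C(=O)OC | starting material
11 | tert-butyl (1R,2S,6R)-6-{3-[(TBS)oxy]propyl}-5-(2,2-dimethoxyacetyl)-2,4-dihydroxy-2-methyl-1-homofarnesylcyclohex-4-ene-1-carboxylate | CC(C)=CCC/C(C)=C/CC/C(C)=C/CC[C@@]1(C(=O)OC(C)(C)C)[C@H](CCCO[Si](C)(C)C(C)(C)C)C(C(=O)C(OC)OC)=C(O)C[C@]1(C)O | intermediate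
12 | tert-butyl (1R,2S,6R)-6-{3-[(TBS)oxy]propyl}-5-(2,2-dimethoxyacetyl)-2-hydroxy-2-methyl-4-{[(trifluoromethyl)sulfonyl]oxy}-1-homofarnesylcyclohex-4-ene-1-carboxylate | CC(C)=CCC/C(C)=C/CC/C(C)=C/CC[C@@]1(C(=O)OC(C)(C)C)[C@H](CCCO[Si](C)(C)C(C)(C)C)C(C(=O)C(OC)OC)=C(OS(=O)(=O)C(F)(F)F)C[C@]1(C)O | intermediate
13 | tert-butyl (1R,2S,6R)-6-{3-[(TBS)oxy]propyl}-5-(2,2-dimethoxyacetyl)-2-hydroxy-2-methyl-1-homofarnesylcyclohex-4-ene-1-carboxylate | CC(C)=CCC/C(C)=C/CC/C(C)=C/CC[C@@]1(C(=O)OC(C)(C)C)[C@H](CCCO[Si](C)(C)C(C)(C)C)C(C(=O)C(OC)OC)=CC[C@]1(C)O | intermediate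
14 | tert-butyl (1R,2S,6R)-6-{3-[(TBS)oxy]propyl}-5-(3,3-dimethoxyprop-1-en-2-yl)-2-hydroxy-2-methyl-1-homofarnesylcyclohex-4-ene-1-carboxylate | CC(C)=CCC/C(C)=C/CC/C(C)=C/CC[C@@]1(C(=O)OC(C)(C)C)[C@H](CCCO[Si](C)(C)C(C)(C)C)C(C(=C)C(OC)OC)=CC[C@]1(C)O | intermediate
15 | tert-butyl (1R,2S,5Z,6R)-6-{3-[(TBS)oxy]propyl}-5-(1,1-dimethoxypropan-2-ylidene)-2-hydroxy-2-methyl-1-homofarnesylcyclohexane-1-carboxylate | CC(C)=CCC/C(C)=C/CC/C(C)=C/CC[C@@]1(C(=O)OC(C)(C)C)[C@H](CCCO[Si](C)(C)C(C)(C)C)/C(=C(/C)C(OC)OC)CC[C@]1(C)O | intermediate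
16 | (1S,2S,3R,4Z)-3-{3-[(TBS)oxy]propyl}-4-(1,1-dimethoxypropan-2-ylidene)-2-(hydroxymethyl)-1-methyl-2-homofarnesylcyclohexan-1-ol | CC(C)=CCC/C(C)=C/CC/C(C)=C/CC[C@@]1(CO)[C@H](CCCO[Si](C)(C)C(C)(C)C)/C(=C(/C)C(OC)OC)CC[C@]1(C)O | intermediate
17 | (2Z)-2-[(2R,3S,4S)-2-{3-[(TBS)oxy]propyl}-4-hydroxy-3-(hydroxymethyl)-4-methyl-3-homofarnesylcyclohexylidene]propanal | CC(C)=CCC/C(C)=C/CC/C(C)=C/CC[C@@]1(CO)[C@H](CCCO[Si](C)(C)C(C)(C)C)/C(=C(/C)C=O)CC[C@]1(C)O | intermediate
18 | (2Z)-2-[(2R,3S,4S)-4-hydroxy-3-(hydroxymethyl)-2-(3-hydroxypropyl)-4-methyl-3-[(3E,7E)-4,8,12-trimethyltrideca-3,7,11-trien-1-yl]cyclohexylidene]propanal | CC(C)=CCC/C(C)=C/CC/C(C)=C/CC[C@@]1(CO)[C@H](CCCO)/C(=C(/C)C=O)CC[C@]1(C)O | target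

**Count and risks**

Total steps: 12. Longest linear sequence: 11 steps (1 → 2 → 4 → 8 → 9 → 11 → 12 → 13 → 14 → 15 → 16 → 18).

Steps most likely to fail:

Step 4. The α-branched acyclic keto ester may add slowly to the β-substituted enone, or with poor facial selectivity at C1 or poor simple diastereoselectivity at C2. Fallback, from 4 and 5 back to 8: aldehyde 5 is olefinated with (triphenylphosphoranylidene)acetaldehyde to (2E)-6-[(tert-butyldimethylsilyl)oxy]hex-2-enal F1. Keto ester 4 is then added to F1 under bifunctional base and hydrogen-bond catalysis by a 6′-hydroxycinchona alkaloid (9-O-benzylcupreidine or its quinine-derived pseudoenantiomer, whichever gives the 2R,3R series), a reaction class that builds adjacent quaternary and tertiary centres from α-substituted keto esters and β-substituted enals, to give tert-butyl (2R,3R)-2-acetyl-3-{3-[(TBS)oxy]propyl}-5-oxo-2-homofarnesylpentanoate F2. Chemoselective methyl addition to the aldehyde with MeTi(OiPr)3 gives tert-butyl (2R,3R)-2-acetyl-3-{3-[(TBS)oxy]propyl}-5-hydroxy-2-homofarnesylhexanoate F3 (epimers at the carbinol), and Dess–Martin oxidation returns 8.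

Step 7. Sulfonylation may take place at the exocyclic enol oxygen or give mixtures, which would put the later hydrogen on the wrong carbon. Fallback, from 9 back to 14, avoiding the β-diketone altogether: the lithium enolate of 9 is alkenylated at C3 with 2-bromo-3,3-dimethoxyprop-1-ene (Pd2(dba)3, P(tBu)3, LiN(SiMe3)2, toluene) to give tert-butyl (1R,2S,6R)-6-{3-[(TBS)oxy]propyl}-5-(3,3-dimethoxyprop-1-en-2-yl)-2-hydroxy-2-methyl-4-oxo-1-homofarnesylcyclohexane-1-carboxylate F4. NaBH4 reduces the C4 ketone to tert-butyl (1R,2S,6R)-6-{3-[(TBS)oxy]propyl}-5-(3,3-dimethoxyprop-1-en-2-yl)-2,4-dihydroxy-2-methyl-1-homofarnesylcyclohexane-1-carboxylate F5, and dehydration of the secondary alcohol with Martin sulfurane, expected toward the allylic hydrogen at C3, gives diene 14.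

Step 10. Crowding around C2 may prevent the diene from reaching the s-cis chromium complex, turnover may be slow, or reduction may go further. Fallback, from 14 to 18, trading mechanistic control of geometry for thermodynamic control: diimide (dipotassium azodicarboxylate, AcOH) reduces only the terminal methylene to give tert-butyl (1R,2S,6R)-6-{3-[(TBS)oxy]propyl}-5-(1,1-dimethoxypropan-2-yl)-2-hydroxy-2-methyl-1-homofarnesylcyclohex-4-ene-1-carboxylate F6. LiAlH4 gives (1S,2S,3R)-3-{3-[(TBS)oxy]propyl}-4-(1,1-dimethoxypropan-2-yl)-2-(hydroxymethyl)-1-methyl-2-homofarnesylcyclohex-4-en-1-ol F7, and aqueous acetic acid releases 2-[(4S,5S,6R)-4-hydroxy-5-(hydroxymethyl)-6-(3-hydroxypropyl)-4-methyl-5-homofarnesylcyclohex-1-en-1-yl]propanal F8. DBU then moves the double bond into conjugation to give 18 together with its (2E) isomer F9; the isomers are separated by chromatography and F9 is re-equilibrated (catalytic iodine or thiophenol/AIBN) and recycled.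

**Further compounds**

F1 | step 4 | (2E)-6-[(tert-butyldimethylsilyl)oxy]hex-2-enal | O=C/C=C/CCCO[Si](C)(C)C(C)(C)C
F2 | step 4 | tert-butyl (2R,3R)-2-acetyl-3-{3-[(TBS)oxy]propyl}-5-oxo-2-homofarnesylpentanoate | CC(C)=CCC/C(C)=C/CC/C(C)=C/CC[C@@](C(C)=O)(C(=O)OC(C)(C)C)[C@H](CCCO[Si](C)(C)C(C)(C)C)CC=O
F3 | step 4 | tert-butyl (2R,3R)-2-acetyl-3-{3-[(TBS)oxy]propyl}-5-hydroxy-2-homofarnesylhexanoate | CC(C)=CCC/C(C)=C/CC/C(C)=C/CC[C@@](C(C)=O)(C(=O)OC(C)(C)C)[C@H](CCCO[Si](C)(C)C(C)(C)C)CC(C)O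
F4 | step 7 | tert-butyl (1R,2S,6R)-6-{3-[(TBS)oxy]propyl}-5-(3,3-dimethoxyprop-1-en-2-yl)-2-hydroxy-2-methyl-4-oxo-1-homofarnesylcyclohexane-1-carboxylate | CC(C)=CCC/C(C)=C/CC/C(C)=C/CC[C@@]1(C(=O)OC(C)(C)C)[C@H](CCCO[Si](C)(C)C(C)(C)C)C(C(=C)C(OC)OC)C(=O)C[C@]1(C)O
F5 | step 7 | tert-butyl (1R,2S,6R)-6-{3-[(TBS)oxy]propyl}-5-(3,3-dimethoxyprop-1-en-2-yl)-2,4-dihydroxy-2-methyl-1-homofarnesylcyclohexane-1-carboxylate | CC(C)=CCC/C(C)=C/CC/C(C)=C/CC[C@@]1(C(=O)OC(C)(C)C)[C@H](CCCO[Si](C)(C)C(C)(C)C)C(C(=C)C(OC)OC)C(O)C[C@]1(C)O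
F6 | step 10 | tert-butyl (1R,2S,6R)-6-{3-[(TBS)oxy]propyl}-5-(1,1-dimethoxypropan-2-yl)-2-hydroxy-2-methyl-1-homofarnesylcyclohex-4-ene-1-carboxylate | CC(C)=CCC/C(C)=C/CC/C(C)=C/CC[C@@]1(C(=O)OC(C)(C)C)[C@H](CCCO[Si](C)(C)C(C)(C)C)C(C(C)C(OC)OC)=CC[C@]1(C)O
F7 | step 10 | (1S,2S,3R)-3-{3-[(TBS)oxy]propyl}-4-(1,1-dimethoxypropan-2-yl)-2-(hydroxymethyl)-1-methyl-2-homofarnesylcyclohex-4-en-1-ol | CC(C)=CCC/C(C)=C/CC/C(C)=C/CC[C@@]1(CO)[C@H](CCCO[Si](C)(C)C(C)(C)C)C(C(C)C(OC)OC)=CC[C@]1(C)O
F8 | step 10 | 2-[(4S,5S,6R)-4-hydroxy-5-(hydroxymethyl)-6-(3-hydroxypropyl)-4-methyl-5-homofarnesylcyclohex-1-en-1-yl]propanal | CC(C)=CCC/C(C)=C/CC/C(C)=C/CC[C@@]1(CO)[C@H](CCCO)C(C(C)C=O)=CC[C@]1(C)O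
F9 | step 10 | (2E)-2-[(2R,3S,4S)-4-hydroxy-3-(hydroxymethyl)-2-(3-hydroxypropyl)-4-methyl-3-homofarnesylcyclohexylidene]propanal | CC(C)=CCC/C(C)=C/CC/C(C)=C/CC[C@@]1(CO)[C@H](CCCO)/C(=C(\C)C=O)CC[C@]1(C)O
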